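## Retrosynthetic overview

- Numbering (1H-indene) used for all ring compounds in the Why lines: cyclopentene C1(H)(CH3)–C2H=C3(Et), ring fusion C3a/C7a, C4(CH3)(CO2H), C5(Et)(dienyl), C6H=C7(CH3).
- Enabling feature: in the cyclopentene ring (C1, C2, C3, C3a, C7a) the sp3 carbon C1 carries only H and CH3 and lies 1,5 to the olefinic CH C2. Cutting C1–C2 and removing C2 as a one-carbon unit leaves a plain ethyl group on C7a and an ethyl ketone (C3) on C3a, trans to each other on the cyclohexene.
- Disconnections: (a) C5 dienyl by Horner–Wadsworth–Emmons olefination of a C5 aldehyde, CO2H unmasked from a tert-butyl ester; (b) cyclopentene by alkylidene-carbene 1,5 C–H insertion (C1–C2 bond, C2 from Me3SiCHN2); (c) cyclohexene with the four contiguous stereocentres C7a, C3a, C4, C5 (vicinal quaternary C4/C5) by a catalytic asymmetric Diels–Alder reaction of a 2-ethyl-4-methylheptadienyl silyl ether with ethyl (E)-3-methyl-4-oxobut-2-enoate; (d) diene by olefination of (E)-2-methylpent-2-enal.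
- Ring order: cyclohexene first (step 4), cyclopentene last (step 9).

Key step: step 9

Assumption: the enal face selected by the oxazaborolidinium catalyst in step 4 is taken from the usual formyl-bound model for α-substituted enals and the catalyst is written as the (R)-prolinol-derived enantiomer; if the adduct proved to be the mirror image, the (S)-catalyst would be used and nothing else in the route changes.

## Route

Step 1
Reactants: 1 (E)-2-methylpent-2-enal; 2 triethyl 2-phosphonobutanoate
Product: 3 ethyl (2E,4E)-2-ethyl-4-methylhepta-2,4-dienoate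
Conditions: NaH, THF, 0 °C → rt
Reagents that add atoms: none
Why: Horner–Wadsworth–Emmons olefination of an enal with an α-branched stabilised phosphonate anion should give the trisubstituted (E)-enoate, which places the ester carbon (the future C5 side-chain carbon) trans and the ethyl group cis to the diene chain; no stereocentre is formed.

Step 2
Reactants: 3 ethyl (2E,4E)-2-ethyl-4-methylhepta-2,4-dienoate
Product: 4 (2E,4E)-2-ethyl-4-methylhepta-2,4-dien-1-ol
Conditions: iBu2AlH (2.2 equiv), CH2Cl2, −78 → 0 °C; aq potassium sodium tartrate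
Reagents that add atoms: none
Why: 1,2-reduction of a conjugated ester by iBu2AlH stops at the allylic alcohol and leaves both trisubstituted double bonds and their geometry untouched.

Step 3
Reactants: 4 (2E,4E)-2-ethyl-4-methylhepta-2,4-dien-1-ol
Product: 5 tert-butyl{[(2E,4E)-2-ethyl-4-methylhepta-2,4-dien-1-yl]oxy}diphenylsilane
Conditions: tBuPh2SiCl, imidazole, DMF, rt
Reagents that add atoms: tert-butyl(chloro)diphenylsilane, CC(C)(C)[Si](Cl)(c1ccccc1)c1ccccc1
Why: Standard silylation of a primary allylic alcohol gives an ether that should tolerate the Lewis acid of step 4 and the organometallic reagents of steps 7 to 9.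

Step 4
Reactants: 5 tert-butyl{[(2E,4E)-2-ethyl-4-methylhepta-2,4-dien-1-yl]oxy}diphenylsilane; 6 ethyl (2E)-3-methyl-4-oxobut-2-enoate
Product: 7 ethyl (1S,2S,5S,6R)-5-{[tert-butyl(diphenyl)silyl]oxymethyl}-2,5-diethyl-6-formyl-3,6-dimethylcyclohex-3-ene-1-carboxylate
Conditions: (3aR)-1-(2-methylphenyl)-3,3-diphenyltetrahydro-1H,3H-pyrrolo[1,2-c][1,3,2]oxazaborole + HN(SO2CF3)2 (20 mol % each), CH2Cl2, −78 → −20 °C
Reagents that add atoms: none
Why: In this catalytic asymmetric Diels–Alder reaction of an α-methyl enal the formyl-bound oxazaborolidinium cation makes the ester-bearing carbon of 6 the electrophilic terminus, so it bonds to the monosubstituted, most nucleophilic diene terminus (C3a–C7a) while the crowded C4–C5 bond closes late in an asynchronous transition state; with the formyl group endo and the ester exo (which also keeps the ester clear of the C7 methyl group) the (E,E)-diene and (E)-dienophile geometries translate into the required relative configuration at C7a, C3a, C4 and C5, and the catalyst, by shielding one enal face, sets the absolute configuration.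

Step 5
Reactants: 7 ethyl (1S,2S,5S,6R)-5-{[tert-butyl(diphenyl)silyl]oxymethyl}-2,5-diethyl-6-formyl-3,6-dimethylcyclohex-3-ene-1-carboxylate
Product: 8 (1R,2S,5S,6S)-2-{[tert-butyl(diphenyl)silyl]oxymethyl}-6-(ethoxycarbonyl)-2,5-diethyl-1,4-dimethylcyclohex-3-ene-1-carboxylic acid
Conditions: NaClO2, NaH2PO4, 2-methylbut-2-ene (large excess), tBuOH/H2O, rt
Reagents that add atoms: sodium chlorite, [Na+].[O-]Cl=O
Why: Pinnick oxidation converts the aldehyde, which has no α-hydrogen and cannot epimerise, into the acid under weakly acidic conditions, and the alkene scavenger removes hypochlorous acid before it can attack the ring double bond.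

Step 6
Reactants: 8 (1R,2S,5S,6S)-2-{[tert-butyl(diphenyl)silyl]oxymethyl}-6-(ethoxycarbonyl)-2,5-diethyl-1,4-dimethylcyclohex-3-ene-1-carboxylic acid
Product: 9 1-tert-butyl 2-ethyl (1R,2S,3S,6S)-6-{[tert-butyl(diphenyl)silyl]oxymethyl}-3,6-diethyl-1,4-dimethylcyclohex-4-ene-1,2-dicarboxylate
Conditions: tert-butyl 2,2,2-trichloroacetimidate, cyclohexane/CH2Cl2, rt
Reagents that add atoms: tert-butyl 2,2,2-trichloroacetimidate, CC(C)(C)OC(=N)C(Cl)(Cl)Cl
Why: O-alkylation of the acid by the protonated imidate transfers a tert-butyl cation to the carboxylate oxygen and is therefore insensitive to crowding at the C4 carboxyl carbon; the tert-butyl ester is chosen because it resists attack by the neighbouring C5 hydroxymethyl group set free in step 10.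

Step 7
Reactants: 9 1-tert-butyl 2-ethyl (1R,2S,3S,6S)-6-{[tert-butyl(diphenyl)silyl]oxymethyl}-3,6-diethyl-1,4-dimethylcyclohex-4-ene-1,2-dicarboxylate
Product: 10 tert-butyl (1R,2S,5S,6S)-2-{[tert-butyl(diphenyl)silyl]oxymethyl}-2,5-diethyl-6-[methoxy(methyl)carbamoyl]-1,4-dimethylcyclohex-3-ene-1-carboxylate
Conditions: MeNH(OMe)·HCl, iPrMgCl, THF, −20 → 0 °C
Reagents that add atoms: N,O-dimethylhydroxylamine hydrochloride, CNOC.Cl
Why: Aminolysis by the chloromagnesium amide (Weinreb amide formation) should occur only at the ethyl ester on C3a because the tert-butyl ester on the quaternary C4 is inert, and C3a should keep its configuration since its acyl group already lies trans to the C7a ethyl group.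

Step 8
Reactants: 10 tert-butyl (1R,2S,5S,6S)-2-{[tert-butyl(diphenyl)silyl]oxymethyl}-2,5-diethyl-6-[methoxy(methyl)carbamoyl]-1,4-dimethylcyclohex-3-ene-1-carboxylate
Product: 11 tert-butyl (1R,2S,5S,6S)-2-{[tert-butyl(diphenyl)silyl]oxymethyl}-2,5-diethyl-1,4-dimethyl-6-propanoylcyclohex-3-ene-1-carboxylate
Conditions: EtMgBr, THF, 0 °C; aq NH4Cl
Reagents that add atoms: ethylmagnesium bromide, CC[Mg]Br
Why: Acyl substitution of an N-methoxy-N-methylamide by a Grignard reagent (Weinreb ketone synthesis) gives the ethyl ketone without over-addition because the carbonyl group is released only on work-up, and the tert-butyl ester is not attacked.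

Step 9
Reactants: 11 tert-butyl (1R,2S,5S,6S)-2-{[tert-butyl(diphenyl)silyl]oxymethyl}-2,5-diethyl-1,4-dimethyl-6-propanoylcyclohex-3-ene-1-carboxylate
Product: 15 tert-butyl (1R,3aR,4R,5S,7aS)-5-{[tert-butyl(diphenyl)silyl]oxymethyl}-3,5-diethyl-1,4,7-trimethyl-3a,4,5,7a-tetrahydro-1H-indene-4-carboxylate, via lithium alkoxide adduct 12 (not isolated), via diazoalkene 13 (not isolated), via alkylidene carbene 14 (not isolated)
Conditions: Me3SiCHN2, n-BuLi, THF, −78 °C; then 11, −78 °C → rt
Reagents that add atoms: (trimethylsilyl)diazomethane, C[Si](C)(C)C=[N+]=[N-]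
Why: Lithiated trimethylsilyldiazomethane adds to the C3 ketone to give alkoxide 12, which loses lithium trimethylsilanolate (Peterson-type elimination) to give diazoalkene 13 and then N2 to give the singlet alkylidene carbene 14; the closest known reaction type is exactly this alkylidene-carbene 1,5 C–H insertion of dialkyl ketones, a standard cyclopentene synthesis. The cyclopentene ring (C1, C2, C3, C3a, C7a) closes in one bond-forming event, C2–C1, by concerted insertion of the carbene carbon C2 into a methylene C–H bond of the C7a ethyl group through a five-membered transition state. C1 is the only new stereocentre: insertion proceeds with retention, and of the two diastereotopic hydrogens the one should be replaced whose transition state keeps the C1 methyl group on the face of H-7a, away from the C7a–C7 bond and the C7 methyl group (syn-pentane strain in the alternative), which gives the (1R) configuration. The trans ring fusion is inherited, not created: C3a and C7a are untouched, and only the half-chair with both substituents pseudo-equatorial brings the carbene within reach of the ethyl CH2. The step needs site selectivity for this secondary C–H bond over the primary C–H bonds of the C4 methyl group (also 1,5) and chemoselectivity over addition to the C6=C7 double bond or the ester carbonyl; the known preference of alkylidene carbenes for secondary over primary C–H bonds, the anti disposition of the ring alkene to the carbene-bearing carbon in the reactive conformer, the shielding of the tert-butyl ester and the deliberate absence of the dienyl chain at this stage should secure it. Alkyl 1,2-shift to an alkyne, the usual escape route of such carbenes, is slow when both carbene substituents are alkyl groups.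

Step 10
Reactants: 15 tert-butyl (1R,3aR,4R,5S,7aS)-5-{[tert-butyl(diphenyl)silyl]oxymethyl}-3,5-diethyl-1,4,7-trimethyl-3a,4,5,7a-tetrahydro-1H-indene-4-carboxylate
Product: 16 tert-butyl (1R,3aR,4R,5S,7aS)-3,5-diethyl-5-(hydroxymethyl)-1,4,7-trimethyl-3a,4,5,7a-tetrahydro-1H-indene-4-carboxylate
Conditions: Bu4NF, AcOH (1:1), THF, rt
Reagents that add atoms: none
Why: Fluoride cleaves the silyl ether through the strong Si–F bond, and the acetic acid buffer together with the tert-butyl ester should prevent the liberated alcohol from lactonising onto the cis C4 carboxyl group.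

Step 11
Reactants: 16 tert-butyl (1R,3aR,4R,5S,7aS)-3,5-diethyl-5-(hydroxymethyl)-1,4,7-trimethyl-3a,4,5,7a-tetrahydro-1H-indene-4-carboxylate
Product: 17 tert-butyl (1R,3aR,4R,5S,7aS)-3,5-diethyl-5-formyl-1,4,7-trimethyl-3a,4,5,7a-tetrahydro-1H-indene-4-carboxylate
Conditions: Dess–Martin periodinane (1,1,1-triacetoxy-1,1-dihydro-1,2-benziodoxol-3(1H)-one), CH2Cl2, rt
Reagents that add atoms: none
Why: Dess–Martin oxidation of the primary alcohol gives an aldehyde that cannot enolise or epimerise because C5 is quaternary.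

Step 12
Reactants: 17 tert-butyl (1R,3aR,4R,5S,7aS)-3,5-diethyl-5-formyl-1,4,7-trimethyl-3a,4,5,7a-tetrahydro-1H-indene-4-carboxylate; 18 diethyl [(2E)-3-phenylprop-2-en-1-yl]phosphonate
Product: 19 tert-butyl (1R,3aR,4R,5S,7aS)-3,5-diethyl-1,4,7-trimethyl-5-[(1E,3E)-4-phenylbuta-1,3-dien-1-yl]-3a,4,5,7a-tetrahydro-1H-indene-4-carboxylate
Conditions: LiN(SiMe3)2, THF, −78 °C; then 17, −78 °C → rt
Reagents that add atoms: none
Why: Horner–Wadsworth–Emmons olefination with the allylic phosphonate anion should form the new double bond with E geometry while the cinnamyl E double bond is carried over unchanged, so the (1E,3E)-dienyl chain is built on the quaternary C5 without touching a stereocentre.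

Step 13
Reactants: 19 tert-butyl (1R,3aR,4R,5S,7aS)-3,5-diethyl-1,4,7-trimethyl-5-[(1E,3E)-4-phenylbuta-1,3-dien-1-yl]-3a,4,5,7a-tetrahydro-1H-indene-4-carboxylate
Product: 21 (1R,3aR,4R,5S,7aS)-3,5-diethyl-1,4,7-trimethyl-5-[(1E,3E)-4-phenylbuta-1,3-dien-1-yl]-3a,4,5,7a-tetrahydro-1H-indene-4-carboxylic acid, via trimethylsilyl ester 20 (not isolated)
Conditions: Me3SiOSO2CF3, 2,6-lutidine, CH2Cl2, 0 °C → rt; then pH 6 phosphate buffer
Reagents that add atoms: none
Why: The silyl triflate converts the tert-butyl ester into the trimethylsilyl ester 20 by O-silylation and loss of the tert-butyl group as isobutene to the hindered base, a cleavage that needs no nucleophilic attack at the crowded carbonyl and produces no strong protic acid that could add the carboxyl group across the neighbouring diene or ring alkene, and the buffered work-up hydrolyses 20 to the acid.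

## Compound list

1 | (E)-2-methylpent-2-enal | CC/C=C(\C)C=O | starting material
2 | triethyl 2-phosphonobutanoate | CCOC(=O)C(CC)P(=O)(OCC)OCC | starting material
3 | ethyl (2E,4E)-2-ethyl-4-methylhepta-2,4-dienoate | CC/C=C(C)/C=C(CC)/C(=O)OCC | intermediate
4 | (2E,4E)-2-ethyl-4-methylhepta-2,4-dien-1-ol | CC/C=C(C)/C=C(CC)/CO | intermediate
5 | tert-butyl{[(2E,4E)-2-ethyl-4-methylhepta-2,4-dien-1-yl]oxy}diphenylsilane | CC/C=C(C)/C=C(CC)/CO[Si](c1ccccc1)(c1ccccc1)C(C)(C)C | intermediate
6 | ethyl (2E)-3-methyl-4-oxobut-2-enoate | CCOC(=O)/C=C(\C)C=O | starting material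
7 | ethyl (1S,2S,5S,6R)-5-{[tert-butyl(diphenyl)silyl]oxymethyl}-2,5-diethyl-6-formyl-3,6-dimethylcyclohex-3-ene-1-carboxylate | CC[C@@H]1C(C)=C[C@@](CO[Si](c2ccccc2)(c2ccccc2)C(C)(C)C)(CC)[C@](C)(C=O)[C@H]1C(=O)OCC | intermediate
8 | (1R,2S,5S,6S)-2-{[tert-butyl(diphenyl)silyl]oxymethyl}-6-(ethoxycarbonyl)-2,5-diethyl-1,4-dimethylcyclohex-3-ene-1-carboxylic acid | CC[C@@H]1C(C)=C[C@@](CO[Si](c2ccccc2)(c2ccccc2)C(C)(C)C)(CC)[C@](C)(C(=O)O)[C@H]1C(=O)OCC | intermediate
9 | 1-tert-butyl 2-ethyl (1R,2S,3S,6S)-6-{[tert-butyl(diphenyl)silyl]oxymethyl}-3,6-diethyl-1,4-dimethylcyclohex-4-ene-1,2-dicarboxylate | CC[C@@H]1C(C)=C[C@@](CO[Si](c2ccccc2)(c2ccccc2)C(C)(C)C)(CC)[C@](C)(C(=O)OC(C)(C)C)[C@H]1C(=O)OCC | intermediate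
10 | tert-butyl (1R,2S,5S,6S)-2-{[tert-butyl(diphenyl)silyl]oxymethyl}-2,5-diethyl-6-[methoxy(methyl)carbamoyl]-1,4-dimethylcyclohex-3-ene-1-carboxylate | CC[C@@H]1C(C)=C[C@@](CO[Si](c2ccccc2)(c2ccccc2)C(C)(C)C)(CC)[C@](C)(C(=O)OC(C)(C)C)[C@H]1C(=O)N(C)OC | intermediate
11 | tert-butyl (1R,2S,5S,6S)-2-{[tert-butyl(diphenyl)silyl]oxymethyl}-2,5-diethyl-1,4-dimethyl-6-propanoylcyclohex-3-ene-1-carboxylate | CC[C@@H]1C(C)=C[C@@](CO[Si](c2ccccc2)(c2ccccc2)C(C)(C)C)(CC)[C@](C)(C(=O)OC(C)(C)C)[C@H]1C(=O)CC | intermediate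
12 | lithium alkoxide from addition of lithiated (trimethylsilyl)diazomethane to the ketone of 11 (ring configuration of 11; carbinol carbon undefined) | CC[C@@H]1C(C)=C[C@@](CO[Si](c2ccccc2)(c2ccccc2)C(C)(C)C)(CC)[C@](C)(C(=O)OC(C)(C)C)[C@H]1C([O-])(CC)C(=[N+]=[N-])[Si](C)(C)C.[Li+] | intermediate (not isolated)
13 | 6-(1-diazobut-1-en-2-yl) analogue of 11 (diazoalkene; ring configuration of 11) | CC[C@@H]1C(C)=C[C@@](CO[Si](c2ccccc2)(c2ccccc2)C(C)(C)C)(CC)[C@](C)(C(=O)OC(C)(C)C)[C@H]1C(CC)=C=[N+]=[N-] | intermediate (not isolated)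
14 | alkylidene carbene from 13 (divalent terminal carbon; ring configuration of 11) | CC[C@@H]1C(C)=C[C@@](CO[Si](c2ccccc2)(c2ccccc2)C(C)(C)C)(CC)[C@](C)(C(=O)OC(C)(C)C)[C@H]1C(CC)=[C] | intermediate (not isolated)
15 | tert-butyl (1R,3aR,4R,5S,7aS)-5-{[tert-butyl(diphenyl)silyl]oxymethyl}-3,5-diethyl-1,4,7-trimethyl-3a,4,5,7a-tetrahydro-1H-indene-4-carboxylate | CCC1=C[C@@H](C)[C@@H]2C(C)=C[C@@](CO[Si](c3ccccc3)(c3ccccc3)C(C)(C)C)(CC)[C@](C)(C(=O)OC(C)(C)C)[C@@H]12 | intermediate
16 | tert-butyl (1R,3aR,4R,5S,7aS)-3,5-diethyl-5-(hydroxymethyl)-1,4,7-trimethyl-3a,4,5,7a-tetrahydro-1H-indene-4-carboxylate | CCC1=C[C@@H](C)[C@@H]2C(C)=C[C@@](CO)(CC)[C@](C)(C(=O)OC(C)(C)C)[C@@H]12 | intermediate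
17 | tert-butyl (1R,3aR,4R,5S,7aS)-3,5-diethyl-5-formyl-1,4,7-trimethyl-3a,4,5,7a-tetrahydro-1H-indene-4-carboxylate | CCC1=C[C@@H](C)[C@@H]2C(C)=C[C@@](C=O)(CC)[C@](C)(C(=O)OC(C)(C)C)[C@@H]12 | intermediate
18 | diethyl [(2E)-3-phenylprop-2-en-1-yl]phosphonate | CCOP(=O)(C/C=C/c1ccccc1)OCC | starting material
19 | tert-butyl (1R,3aR,4R,5S,7aS)-3,5-diethyl-1,4,7-trimethyl-5-[(1E,3E)-4-phenylbuta-1,3-dien-1-yl]-3a,4,5,7a-tetrahydro-1H-indene-4-carboxylate | CCC1=C[C@@H](C)[C@@H]2C(C)=C[C@@](/C=C/C=C/c3ccccc3)(CC)[C@](C)(C(=O)OC(C)(C)C)[C@@H]12 | intermediate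
20 | trimethylsilyl ester of the target acid (configuration of 19) | CCC1=C[C@@H](C)[C@@H]2C(C)=C[C@@](/C=C/C=C/c3ccccc3)(CC)[C@](C)(C(=O)O[Si](C)(C)C)[C@@H]12 | intermediate (not isolated)
21 | (1R,3aR,4R,5S,7aS)-3,5-diethyl-1,4,7-trimethyl-5-[(1E,3E)-4-phenylbuta-1,3-dien-1-yl]-3a,4,5,7a-tetrahydro-1H-indene-4-carboxylic acid | CCC1=C[C@@H](C)[C@@H]2C(C)=C[C@@](/C=C/C=C/c3ccccc3)(CC)[C@](C)(C(=O)O)[C@@H]12 | target

## Step count and risks

Total steps: 13. Longest linear sequence: 13 steps (1 → 21); compounds 2, 6 and 18 enter as purchased materials.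

**Step 4 (Diels–Alder reaction).** What may go wrong: the crowded C4–C5 bond may close too slowly under the chiral catalyst, or the catalyst may discriminate poorly between the two enal faces, so that conversion or enantiomeric purity is low. The fallback sets out from 5 and 6 and comes back at 8. The cycloaddition is run with an achiral, stronger Lewis acid (Me2AlCl, CH2Cl2, −78 → 0 °C) to give the racemic aldehyde F1. Oxidation as in step 5 gives the racemic acid F2. F2 is resolved by crystallisation of its salt with 1-phenylethylamine, the 1-phenylethylammonium salt F3 (the amine enantiomer is chosen so that the diastereomeric salt containing 8 is the less soluble one). Acidification of the salt returns enantiopure 8.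

**Step 9 (key step).** What may go wrong: the lithiated diazo reagent may enolise the hindered α-branched ketone instead of adding to it, or the free carbene may discriminate poorly between the two diastereotopic methylene C–H bonds. The fallback sets out from 10 and comes back at 15; it uses a metal carbenoid at the ketone oxidation level.
- MeMgBr (THF, 0 °C) converts 10 into the methyl ketone F4.
- The kinetic enolate of F4 [LiN(SiMe3)2, −78 °C] is acylated with CF3CO2CH2CF3 to the trifluoroacetylated 1,3-diketone F5, which is not isolated.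
- MsN3/Et3N (detrifluoroacetylative diazo transfer) gives the α-diazo ketone F6.
- Rh2(OAc)4 in CH2Cl2 (a bulkier dirhodium carboxylate if the diastereoselectivity needs tuning) effects 1,5 C–H insertion into the same methylene group to give the trans-fused cyclopentanone F7.
- KN(SiMe3)2/PhN(SO2CF3)2 removes a proton from the C2 methylene rather than the ring-fusion methine and gives the enol triflate F8.
- Fe(acac)3-catalysed cross-coupling of F8 with EtMgBr (THF/NMP, −30 °C) installs the C3 ethyl group and gives 15.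

**Step 13 (ester cleavage).** What may go wrong: traces of strong acid may add the liberated carboxyl group across the neighbouring diene or the C6=C7 bond (lactone formation), or may isomerise the diene. The fallback sets out from 19 and comes back at 21; it replaces acidolysis by a redox sequence. LiAlH4 (THF, reflux) reduces the hindered ester to the primary alcohol F9. Dess–Martin oxidation gives the aldehyde F10. Pinnick oxidation (NaClO2, NaH2PO4, large excess of 2-methylbut-2-ene) gives 21.

Further compounds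
F1 | step 4 | racemic ethyl 5-{[tert-butyl(diphenyl)silyl]oxymethyl}-2,5-diethyl-6-formyl-3,6-dimethylcyclohex-3-ene-1-carboxylate (7 and its mirror image, 1:1) | CC[C@@H]1C(C)=C[C@@](CO[Si](c2ccccc2)(c2ccccc2)C(C)(C)C)(CC)[C@](C)(C=O)[C@H]1C(=O)OCC.CC[C@H]1C(C)=C[C@](CO[Si](c2ccccc2)(c2ccccc2)C(C)(C)C)(CC)[C@@](C)(C=O)[C@@H]1C(=O)OCC
F2 | step 4 | racemic 2-{[tert-butyl(diphenyl)silyl]oxymethyl}-6-(ethoxycarbonyl)-2,5-diethyl-1,4-dimethylcyclohex-3-ene-1-carboxylic acid (8 and its mirror image, 1:1) | CC[C@@H]1C(C)=C[C@@](CO[Si](c2ccccc2)(c2ccccc2)C(C)(C)C)(CC)[C@](C)(C(=O)O)[C@H]1C(=O)OCC.CC[C@H]1C(C)=C[C@](CO[Si](c2ccccc2)(c2ccccc2)C(C)(C)C)(CC)[C@@](C)(C(=O)O)[C@@H]1C(=O)OCC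
F3 | step 4 | 1-phenylethylammonium salt of acid 8 (amine stereocentre left unspecified in the SMILES) | CC[C@@H]1C(C)=C[C@@](CO[Si](c2ccccc2)(c2ccccc2)C(C)(C)C)(CC)[C@](C)(C(=O)[O-])[C@H]1C(=O)OCC.CC([NH3+])c1ccccc1
F4 | step 9 | tert-butyl 6-acetyl-2-{[tert-butyl(diphenyl)silyl]oxymethyl}-2,5-diethyl-1,4-dimethylcyclohex-3-ene-1-carboxylate (configuration of 11) | CC[C@@H]1C(C)=C[C@@](CO[Si](c2ccccc2)(c2ccccc2)C(C)(C)C)(CC)[C@](C)(C(=O)OC(C)(C)C)[C@H]1C(C)=O
F5 | step 9 | 6-(4,4,4-trifluoro-3-oxobutanoyl) analogue of F4 (not isolated) | CC[C@@H]1C(C)=C[C@@](CO[Si](c2ccccc2)(c2ccccc2)C(C)(C)C)(CC)[C@](C)(C(=O)OC(C)(C)C)[C@H]1C(=O)CC(=O)C(F)(F)F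
F6 | step 9 | 6-(2-diazoacetyl) analogue of F4 | CC[C@@H]1C(C)=C[C@@](CO[Si](c2ccccc2)(c2ccccc2)C(C)(C)C)(CC)[C@](C)(C(=O)OC(C)(C)C)[C@H]1C(=O)C=[N+]=[N-]
F7 | step 9 | tert-butyl 5-{[tert-butyl(diphenyl)silyl]oxymethyl}-5-ethyl-1,4,7-trimethyl-3-oxo-2,3,3a,4,5,7a-hexahydro-1H-indene-4-carboxylate (trans-fused; configuration as in 15) | O=C1C[C@@H](C)[C@@H]2C(C)=C[C@@](CO[Si](c3ccccc3)(c3ccccc3)C(C)(C)C)(CC)[C@](C)(C(=O)OC(C)(C)C)[C@@H]12
F8 | step 9 | C3 enol trifluoromethanesulfonate of F7 (C2=C3 double bond) | O=S(=O)(OC1=C[C@@H](C)[C@@H]2C(C)=C[C@@](CO[Si](c3ccccc3)(c3ccccc3)C(C)(C)C)(CC)[C@](C)(C(=O)OC(C)(C)C)[C@@H]12)C(F)(F)F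
F9 | step 13 | {3,5-diethyl-1,4,7-trimethyl-5-[(1E,3E)-4-phenylbuta-1,3-dien-1-yl]-3a,4,5,7a-tetrahydro-1H-inden-4-yl}methanol (configuration of 19) | CCC1=C[C@@H](C)[C@@H]2C(C)=C[C@@](/C=C/C=C/c3ccccc3)(CC)[C@](C)(CO)[C@@H]12
F10 | step 13 | 3,5-diethyl-1,4,7-trimethyl-5-[(1E,3E)-4-phenylbuta-1,3-dien-1-yl]-3a,4,5,7a-tetrahydro-1H-indene-4-carbaldehyde (configuration of 19) | CCC1=C[C@@H](C)[C@@H]2C(C)=C[C@@](/C=C/C=C/c3ccccc3)(CC)[C@](C)(C=O)[C@@H]12
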